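Read the green run before spending more starting material.

| flask | starting material | partner | remark | time |
|---|---|---|---|---|
| green | 0.75 M | 1.2 M | run made earlier |  |
| north | 0.60 M | 1.20 M |  | 6.0 h |
| east | 0.80 M | 1.20 M |  | 6.0 h |
| south-west | 1.2 M | 1.20 M |  | 6.0 h |
| west | 2.0 M | 1.20 M |  | 6.0 h |
| north-west | 3.0 M | 1.20 M |  | 6.0 h |

- green (time / h: target / %): 1.00: 0.8; 2.00: 1.6; 3.00: 3.8; 4.00: 5.0; 5.00: 8.7; 6.00: 11.4

(standard deviation of a reading: 0.5 percentage points)

* amount of target at the end, in percent of the starting material charged for north, east, south-west, west, north-west, in this order
* the shape of the row from first to last (falls, then rises / rises, then falls / rises all the way / hardly changes / falls all the way)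

- "hardly changes" means that all values lie within two and a half points (for a concentration: within two and a half percent of the largest)

Two chemists dispute this row. Both take one partner per starting material. Both use the loading, starting material charged per partner charged. North-west has 2.50, its loading. North has 0.500.

The first chemist made the forecast. The green reading grows 3.00-fold from 3.00 h to 6.00 h, and she reads the acceleration as autocatalysis by the target. Her row is 9.1%, 12.4%, 21%, 37%, 37%. The last two nearly tie in her reckoning, and the shape she gives is: rises, then falls. Her ground is “More starting material means more target sooner, so the percentage climbs”. She also sets ceilings of 60% for west and 40% for north-west, which are one over the loading.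

The second chemist reads the same growth as the lag of a queue of intermediates. In a queue of first-order steps, percent depends on time and not on charge. So her row starts from the green 11.4%.

She then compares north and north-west. Both start with partner at 1.20 M. If target stood at the green reading, it would cost north-west 28.5% of its partner and north 5.70%, so north-west would pay more than north. She therefore expects a step that needs partner to slow more in north-west than in north. She commits to a row near the green reading that sags toward north-west.

The flask gives 11.8%, 11.5%, 11.0%, 10.0%, 8.94%. Its shape: falls all the way.

    starting material + intermediate C → side product (k = 7.20 × 10⁻⁴ /M/min)
    intermediate A ⇌ intermediate B (K = 1.00, k = 0.0630 /min)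
    partner + intermediate A → intermediate C (k = 0.00300 /M/min)
    intermediate C → target (k = 0.00210 /min)
    starting material → intermediate A (k = 0.0190 /min)

The sag stands beside the partner: at 6.00 h north-west keeps 31.5% of its partner and north keeps 80.5%. The forecast's ceiling belongs to long times. North-west, with loading 2.50, has a ceiling of 40.0%, and at 60.0 h it holds target 39.5% with the partner, its limiting reagent, at 0%. West, with loading 1.67, has a ceiling of 60.0%, and at 60.0 h it holds target 58.8% with partner at 0.588%.

The readings come from a simulation with constants of no real substance; the scatter is artificial.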